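Ring letters run from A, the 2,4,6-trihydroxyphenyl terminus, to F, the 3,4,5-trihydroxyphenyl terminus. The most crowded ether carbon, A C4, lies between the C3 and C5 hydroxyls and opposite the C1 hydroxyl, and it is never arylated. Ring A is instead grown around an oxygen already bound to ring B. A C3–C4–C5 come from a malonate whose central carbon carries the B1 oxygen, and A C6–C1–C2 come from 3-oxopentanedioate. One base-mediated Claisen/Dieckmann sequence forms A C2–C3 and A C5–C6, closes the ring and aromatises it. The precursor is a dimethyl 2-aryloxymalonate whose aryl group is the permethylated pentamer B–F, assembled convergently (B–C plus D–E–F) by copper-catalysed ether couplings.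

Key step: step 10

**Notation.**
- In rings B, D, E and F, position 1 carries the oxygen pointing towards ring A.
- In rings B, D and E, position 4 carries the oxygen pointing towards ring F.
- In ring C, position 1 carries the oxygen to ring B and position 6 the oxygen to ring D.
- Ar = 4-(2-{4-[3,5-dimethoxy-4-(3,4,5-trimethoxyphenoxy)phenoxy]-3,5-dimethoxyphenoxy}-3,4,5-trimethoxyphenoxy)-3,5-dimethoxyphenyl. This is the permethylated pentamer B–F bonded through B1, with twelve methyl ethers (2+3+2+2+3).
- The target, C36H26O20, has fifteen hydroxyls, five ether oxygens and no stereocentre.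

**Assumption.** Every ether coupling pairs the crowded oxygen (as phenol) with the uncrowded carbon (as halide), because copper catalysis tolerates bulk on the phenol better than on the halide.

**Design points.**
- All ester groups and the base of the key step share methoxide, so ester exchange is degenerate.
- The malonate is attached by SN2 with purchased chloromalonate. This avoids a diazo compound and a metal carbenoid next to five very electron-rich rings.
- Ring B enters without an acceptor group, so base cannot shift it between the two neighbouring oxygens of ring C. Its B1 oxygen is added late by sterically controlled C–H borylation.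
- The formyl group on ring C first activates the halide and then becomes the C6 oxygen.

Step 1
Reactants: 1 5-iodo-1,2,3-trimethoxybenzene; 2 4-bromo-2,6-dimethoxyphenol
Product: 3 5-bromo-1,3-dimethoxy-2-(3,4,5-trimethoxyphenoxy)benzene (E–F bromide)
Conditions: 1 (1.5 equiv), CuI (10 mol %), picolinic acid (20 mol %), K3PO4 (2 equiv), DMSO, 80 °C, Ar
Reagents that add atoms: none
Why: Ligand-accelerated Ullmann diaryl ether synthesis with a catalyst system suited to di-ortho-substituted phenols, in which the C–I bond of 1 (used in excess) should react well ahead of any C–Br bond, the bromide of 2 being further deactivated as its para-phenoxide.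

Step 2
Reactants: 3 E–F bromide
Product: 4 5-iodo-1,3-dimethoxy-2-(3,4,5-trimethoxyphenoxy)benzene (E–F iodide)
Conditions: NaI (2 equiv), CuI (5 mol %), trans-N,N'-dimethylcyclohexane-1,2-diamine (10 mol %), dioxane, 110 °C, Ar
Reagents that add atoms: sodium iodide, [Na+].[I-]
Why: Copper-catalysed aromatic Finkelstein halogen exchange, an equilibrium pulled to the iodide by excess NaI and the poor solubility of NaBr in dioxane, which touches neither methyl nor diaryl ethers.

Step 3
Reactants: 4 E–F iodide; 2 4-bromo-2,6-dimethoxyphenol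
Product: 5 5-bromo-2-[3,5-dimethoxy-4-(3,4,5-trimethoxyphenoxy)phenoxy]-1,3-dimethoxybenzene (D–E–F bromide)
Conditions: 4 (1.25 equiv, surplus recovered), CuI (10 mol %), picolinic acid (20 mol %), K3PO4 (2 equiv), DMSO, 80 °C, Ar
Reagents that add atoms: none
Why: The same chemoselective Ullmann ether coupling as in step 1, now with iodide 4 as the faster partner, so that the bromine of 2 is carried intact to D1.

Step 4
Reactants: 6 5-bromo-1,2,3-trimethoxybenzene
Product: 7 6-bromo-2,3,4-trimethoxybenzaldehyde
Conditions: Cl2CHOMe (1.5 equiv), TiCl4 (2 equiv), CH2Cl2, −10 to 0 °C; ice/1 M HCl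
Reagents that add atoms: dichloromethyl methyl ether, COC(Cl)Cl; water, O
Why: Rieche formylation (Friedel–Crafts attack on the TiCl4-activated dichloromethyl ether) can only hit the two equivalent free positions of 6, each ortho and para to a methoxy group, so a single aldehyde with bromine ortho to CHO should result.

Step 5
Reactants: 7 6-bromo-2,3,4-trimethoxybenzaldehyde; 8 2,6-dimethoxyphenol
Product: 9 6-(2,6-dimethoxyphenoxy)-2,3,4-trimethoxybenzaldehyde (B–C aldehyde)
Conditions: CuI (10 mol %), picolinic acid (20 mol %), K3PO4 (2 equiv), DMSO, 90 °C, Ar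
Reagents that add atoms: none
Why: Ullmann ether coupling in which the ortho-formyl group lowers the electron density at the C–Br carbon and the bromide has only one ortho substituent, which offsets the bulk of the 2,6-dimethoxyphenoxide.

Step 6
Reactants: 9 B–C aldehyde
Product: 11 6-(2,6-dimethoxyphenoxy)-2,3,4-trimethoxyphenol (B–C phenol), via aryl formate 10 (not isolated)
Conditions: mCPBA (1.3 equiv), CH2Cl2, 0 °C to rt; basic aqueous wash; crude 10, K2CO3 (cat.), MeOH, rt
Reagents that add atoms: 3-chloroperoxybenzoic acid, OOC(=O)c1cccc(Cl)c1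
Why: Baeyer–Villiger oxidation of an electron-rich benzaldehyde proceeds with aryl migration to the formate, which base-catalysed methanolysis cleaves, so the formyl group that activated step 5 becomes the C6 oxygen.

Step 7
Reactants: 11 B–C phenol; 5 D–E–F bromide
Product: 12 1-(2,6-dimethoxyphenoxy)-2-{4-[3,5-dimethoxy-4-(3,4,5-trimethoxyphenoxy)phenoxy]-3,5-dimethoxyphenoxy}-3,4,5-trimethoxybenzene (pentamer B–F, hydrogen at B1)
Conditions: CuI (20 mol %), picolinic acid (40 mol %), K3PO4 (2 equiv), DMSO, 105 °C, Ar
Reagents that add atoms: none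
Why: Ullmann ether coupling with one phenol and one unhindered aryl bromide in the flask, so forcing conditions cost no selectivity, and because ring B is electron-rich no Smiles migration of it between the two ortho oxygens of ring C is expected.

Step 8
Reactants: 12 pentamer B–F
Product: 14 ArOH (pentamer phenol with hydroxyl at B1), via B1 pinacol boronate 13 (not isolated)
Conditions: [Ir(OMe)(cod)]2 (3 mol %), 4,4'-di-tert-butyl-2,2'-bipyridine (6 mol %), B2pin2 (1.2 equiv), THF, 80 °C, sealed; then NaBO3·4H2O, THF/H2O, rt
Reagents that add atoms: bis(pinacolato)diboron, CC1(C)OB(OC1(C)C)B1OC(C)(C)C(C)(C)O1 (boryl group of 13); sodium perborate, [Na+].[O-]OB=O (phenol oxygen of 14)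
Why: Sterically governed iridium-catalysed aromatic C–H borylation followed by boronate oxidation, B1–H being the only aromatic C–H of 12 without an ortho substituent while nearly all others sit between two oxygen substituents.

Step 9
Reactants: 14 ArOH; 15 dimethyl 2-chloromalonate
Product: 16 dimethyl 2-(ArO)propanedioate (aryloxymalonate)
Conditions: 15 (1.1 equiv), K2CO3 (1.5 equiv), acetone, 55 °C
Reagents that add atoms: none
Why: Williamson-type SN2 O-alkylation of an unhindered phenoxide by a doubly activated chloride, the standard access to aryloxymalonates, with chloride chosen over bromide to avoid halophilic attack and ring halogenation.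

Step 10
Reactants: 16 aryloxymalonate; 17 dimethyl 3-oxopentanedioate
Product: 19 dimethyl 2,4,6-trihydroxy-5-(ArO)benzene-1,3-dicarboxylate, via open-chain Claisen adduct 18 (not isolated)
Conditions: 17 (3 equiv), NaOMe (4 equiv), MeOH, rt; then 16, MeOH exchanged for diglyme, 120 °C, MeOH distilled off, Ar; 1 M HCl, 0 °C
Reagents that add atoms: none
Why: The sodium enolate of 17 adds through carbon to one ester carbonyl of 16 and expels methoxide (intermolecular Claisen acylation, bond A C2–C3), giving the tricarbonyl anion of 18; enolisation of its remaining methylene (A C6) and attack on the second malonate ester (Dieckmann condensation, bond A C5–C6) give a cyclohexanetrione that enolises three times to the phloroglucinolate, an essentially irreversible sink that drains all earlier equilibria. The closest known reaction type is the alkoxide-mediated condensation of malonic esters with 3-oxoglutaric esters to phloroglucinoldicarboxylates, and aryloxymalonates are established 1,3-bis-electrophiles in NaOMe-mediated cyclocondensations with amidines. Ring A closes by a 6-(enolexo)-exo-trig acyl substitution, the attacked C=O lying outside the forming ring. No stereocentre is created, and the two labile sp3 centres of 18 disappear on aromatisation. The step needs C- over O-acylation and cross- over self-condensation: enol esters, 2-pyranones and the alternative Dieckmann ring through the aryloxy-bearing carbon (quaternary, unable to aromatise) are all reopened by methoxide, the mirror symmetry of both partners leaves one aromatic constitution, and keeping 17 fully enolised and in excess removes the free ketone that its self-condensation requires. Since 17 should be the stronger carbon acid, the chosen base loading leaves much of 16 un-ionised and electrophilic, and distilling off methanol pushes both acyl substitutions forward.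

Step 11
Reactants: 19 ring A diester
Product: 21 2-(ArO)benzene-1,3,5-triol (hexamer with free ring A and rings B–F as dodecamethyl ether), via ring A diacid 20 (not isolated)
Conditions: KOH (10 equiv), degassed H2O/MeOH, reflux, Ar; then HCl to pH 2, 60 °C
Reagents that add atoms: potassium hydroxide, [K+].[OH-] (oxygen of the carboxyl groups of 20 only; it leaves again as CO2)
Why: Ester saponification followed by protodecarboxylation of a 2,4,6-trihydroxyarenecarboxylic acid, which loses CO2 readily through its ring-protonated keto tautomer, while aryl methyl and diaryl ethers are inert to aqueous base and to brief dilute acid.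

Step 12
Reactants: 21 hexamer dodecamethyl ether
Product: 22 target CNP0270681.0
Conditions: BBr3 (30 equiv), CH2Cl2, −78 °C to rt, Ar; ice/H2O; EtOAc extraction; Sephadex LH-20 under Ar
Reagents that add atoms: none
Why: BBr3-mediated aryl methyl ether cleavage (bromide attacks the methyl carbon of the boron-complexed ether) cannot break the diaryl ether bonds, and an aqueous rather than methanolic quench avoids acid-catalysed O-methylation of the phloroglucinol-type rings.

**Compound list**

1 | 5-iodo-1,2,3-trimethoxybenzene | COc1cc(I)cc(OC)c1OC | starting material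
2 | 4-bromo-2,6-dimethoxyphenol | COc1cc(Br)cc(OC)c1O | starting material
3 | 5-bromo-1,3-dimethoxy-2-(3,4,5-trimethoxyphenoxy)benzene | COc1cc(Br)cc(OC)c1Oc1cc(OC)c(OC)c(OC)c1 | intermediate
4 | 5-iodo-1,3-dimethoxy-2-(3,4,5-trimethoxyphenoxy)benzene | COc1cc(I)cc(OC)c1Oc1cc(OC)c(OC)c(OC)c1 | intermediate
5 | 5-bromo-2-[3,5-dimethoxy-4-(3,4,5-trimethoxyphenoxy)phenoxy]-1,3-dimethoxybenzene | COc1cc(Br)cc(OC)c1Oc1cc(OC)c(Oc2cc(OC)c(OC)c(OC)c2)c(OC)c1 | intermediate
6 | 5-bromo-1,2,3-trimethoxybenzene | COc1cc(Br)cc(OC)c1OC | starting material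
7 | 6-bromo-2,3,4-trimethoxybenzaldehyde | COc1cc(Br)c(C=O)c(OC)c1OC | intermediate
8 | 2,6-dimethoxyphenol | COc1cccc(OC)c1O | starting material
9 | 6-(2,6-dimethoxyphenoxy)-2,3,4-trimethoxybenzaldehyde | COc1cccc(OC)c1Oc1cc(OC)c(OC)c(OC)c1C=O | intermediate
10 | 6-(2,6-dimethoxyphenoxy)-2,3,4-trimethoxyphenyl formate (not isolated) | COc1cccc(OC)c1Oc1cc(OC)c(OC)c(OC)c1OC=O | intermediate
11 | 6-(2,6-dimethoxyphenoxy)-2,3,4-trimethoxyphenol | COc1cccc(OC)c1Oc1cc(OC)c(OC)c(OC)c1O | intermediate
12 | permethylated pentamer B–F with hydrogen at B1 | COc1cccc(OC)c1Oc1cc(OC)c(OC)c(OC)c1Oc1cc(OC)c(Oc2cc(OC)c(Oc3cc(OC)c(OC)c(OC)c3)c(OC)c2)c(OC)c1 | intermediate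
13 | B1 pinacol boronate of 12 (not isolated) | COc1cc(B2OC(C)(C)C(C)(C)O2)cc(OC)c1Oc1cc(OC)c(OC)c(OC)c1Oc1cc(OC)c(Oc2cc(OC)c(Oc3cc(OC)c(OC)c(OC)c3)c(OC)c2)c(OC)c1 | intermediate
14 | ArOH, pentamer phenol with hydroxyl at B1 | COc1cc(O)cc(OC)c1Oc1cc(OC)c(OC)c(OC)c1Oc1cc(OC)c(Oc2cc(OC)c(Oc3cc(OC)c(OC)c(OC)c3)c(OC)c2)c(OC)c1 | intermediate
15 | dimethyl 2-chloromalonate | COC(=O)C(Cl)C(=O)OC | starting material
16 | dimethyl 2-(ArO)propanedioate | COC(=O)C(Oc1cc(OC)c(Oc2cc(OC)c(OC)c(OC)c2Oc2cc(OC)c(Oc3cc(OC)c(Oc4cc(OC)c(OC)c(OC)c4)c(OC)c3)c(OC)c2)c(OC)c1)C(=O)OC | intermediate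
17 | dimethyl 3-oxopentanedioate | COC(=O)CC(=O)CC(=O)OC | starting material
18 | dimethyl 2-(ArO)-4-(methoxycarbonyl)-3,5-dioxoheptanedioate (tautomers and labile epimers, not isolated) | COC(=O)CC(=O)C(C(=O)OC)C(=O)C(Oc2cc(OC)c(Oc3cc(OC)c(OC)c(OC)c3Oc3cc(OC)c(Oc4cc(OC)c(Oc5cc(OC)c(OC)c(OC)c5)c(OC)c4)c(OC)c3)c(OC)c2)C(=O)OC | intermediate
19 | dimethyl 2,4,6-trihydroxy-5-(ArO)benzene-1,3-dicarboxylate | COC(=O)c1c(O)c(C(=O)OC)c(O)c(Oc2cc(OC)c(Oc3cc(OC)c(OC)c(OC)c3Oc3cc(OC)c(Oc4cc(OC)c(Oc5cc(OC)c(OC)c(OC)c5)c(OC)c4)c(OC)c3)c(OC)c2)c1O | intermediate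
20 | 2,4,6-trihydroxy-5-(ArO)benzene-1,3-dicarboxylic acid (not isolated) | OC(=O)c1c(O)c(C(=O)O)c(O)c(Oc2cc(OC)c(Oc3cc(OC)c(OC)c(OC)c3Oc3cc(OC)c(Oc4cc(OC)c(Oc5cc(OC)c(OC)c(OC)c5)c(OC)c4)c(OC)c3)c(OC)c2)c1O | intermediate
21 | 2-(ArO)benzene-1,3,5-triol | Oc1cc(O)c(Oc2cc(OC)c(Oc3cc(OC)c(OC)c(OC)c3Oc3cc(OC)c(Oc4cc(OC)c(Oc5cc(OC)c(OC)c(OC)c5)c(OC)c4)c(OC)c3)c(OC)c2)c(O)c1 | intermediate
22 | 2-[4-(2-{4-[3,5-dihydroxy-4-(3,4,5-trihydroxyphenoxy)phenoxy]-3,5-dihydroxyphenoxy}-3,4,5-trihydroxyphenoxy)-3,5-dihydroxyphenoxy]benzene-1,3,5-triol (CNP0270681.0) | Oc1cc(O)c(Oc2cc(O)c(Oc3cc(O)c(O)c(O)c3Oc3cc(O)c(Oc4cc(O)c(Oc5cc(O)c(O)c(O)c5)c(O)c4)c(O)c3)c(O)c2)c(O)c1 | target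

Total step count: 12. Longest linear sequence: 9 steps (steps 4–12 from 6, and equally steps 1–3 followed by 7–12 from 1).

**Steps most likely to fail**

1. **Step 10.**
 - Risk: Proton transfer from the malonate C–H to the enolate may park both partners in unreactive forms. Methoxide may strip a methoxycarbonyl group from the malonate by retro-Claisen cleavage. Self-condensation of the oxoglutarate may consume the nucleophile before cross-acylation occurs.
 - Fallback: It sets out from 12 and rejoins the route at 22. It gives up ring construction in favour of arylating a ready-made ring A phenol. Boronate 13, made as in step 8 but isolated, is converted by copper-mediated iododeboronation (CuI, 1,10-phenanthroline, KI, MeOH/H2O, air, 80 °C) into the B1-iodo pentamer F1. Ullmann coupling with purchased 2,4,6-trimethoxyphenol (CuI, picolinic acid, K3PO4, DMSO, 100 °C) gives the pentadecamethyl ether of the target F2. BBr3 cleavage as in step 12 then leads to 22.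

2. **Step 12.**
 - Risk: Ether cleavage may stall when partly cleaved borate esters precipitate. The pyrogallol-type rings may oxidise in air during isolation of the free polyphenol.
 - Fallback: It sets out from 21 and returns at 22 by a derivatise, purify and release sequence. The crude BBr3 product is not purified but acetylated at once (Ac2O, pyridine, DMAP cat., Ar) to the air-stable pentadecaacetate F3. This is chromatographed on silica, so under-cleaved material can be separated and resubmitted. Catalytic NaOMe in degassed MeOH at 0 °C, neutralised with an acidic ion-exchange resin, then releases 22.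

3. **Step 7.**
 - Risk: C–O bond formation at a phenol flanked by a methoxy and an aryloxy group may be so slow that hydrodebromination of the bromide and oxidative decay of the phenol take over at the required temperature.
 - Fallback: It sets out from 5 and returns at 12 by switching to a room-temperature oxidative coupling. Palladium-catalysed borylation (Pd(OAc)2, XPhos, B2(OH)4, KOAc, EtOH, 80 °C) gives the D–E–F boronic acid F4. Chan–Lam–Evans coupling with 11 (Cu(OAc)2, pyridine, 4 Å molecular sieves, CH2Cl2, dry air, rt) then gives 12.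

**Further compounds**

F1 | step 10 | B1-iodo pentamer B–F | COc1cc(I)cc(OC)c1Oc1cc(OC)c(OC)c(OC)c1Oc1cc(OC)c(Oc2cc(OC)c(Oc3cc(OC)c(OC)c(OC)c3)c(OC)c2)c(OC)c1
F2 | step 10 | pentadecamethyl ether of the target | COc1cc(OC)c(Oc2cc(OC)c(Oc3cc(OC)c(OC)c(OC)c3Oc3cc(OC)c(Oc4cc(OC)c(Oc5cc(OC)c(OC)c(OC)c5)c(OC)c4)c(OC)c3)c(OC)c2)c(OC)c1
F3 | step 12 | pentadecaacetate of the target | CC(=O)Oc1cc(OC(C)=O)c(Oc2cc(OC(C)=O)c(Oc3cc(OC(C)=O)c(OC(C)=O)c(OC(C)=O)c3Oc3cc(OC(C)=O)c(Oc4cc(OC(C)=O)c(Oc5cc(OC(C)=O)c(OC(C)=O)c(OC(C)=O)c5)c(OC(C)=O)c4)c(OC(C)=O)c3)c(OC(C)=O)c2)c(OC(C)=O)c1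
F4 | step 7 | {4-[3,5-dimethoxy-4-(3,4,5-trimethoxyphenoxy)phenoxy]-3,5-dimethoxyphenyl}boronic acid | COc1cc(B(O)O)cc(OC)c1Oc1cc(OC)c(Oc2cc(OC)c(OC)c(OC)c2)c(OC)c1
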